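The moment of reading comes when 20% of the starting material has been converted, and the spring run reaches it near 80.0 s, with 81% left and 14% as target.

- spring: starting material 14 mM; second substrate 14 mM; partner 7 mM; free catalyst 1 mM; run made earlier
- flask: starting material 14 mM; second substrate 14.0 mM; partner 7.00 mM; free catalyst 0.70 mM

- spring (time / s: target / %, starting material / %): 10.0: 2, 98; 20.0: 2, 94; 30.0: 5, 92; 50.0: 7, 88; 80.0: 14, 81; 90.0: 16, 83; 120: 15, 78

(readings scatter by 1.5 percentage points)

- the numbers in the tables scatter with a standard deviation of 1.5 percentage points
- reactions considered so far: starting material + free catalyst <-> catalyst intermediate A; partner + catalyst intermediate A -> free catalyst + target; second substrate + free catalyst <-> catalyst intermediate B; partner + catalyst intermediate B -> free catalyst + second product; partner -> decomposed reagent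
- what is bound to the catalyst counts as converted
- no earlier run changes the charge of free catalyst; that part of a forecast is a guess
- no earlier run changes the charge of second substrate; that part of a forecast is a guess
- no earlier run changes the charge of partner; that part of a forecast is a guess

- apparent order in partner when 20% of the starting material are converted (percent change of the rate of making target for one percent more partner charged)
- apparent order in second substrate when 20% of the starting material are converted (percent change of the rate of making target for one percent more second substrate charged)

Target forms at a rate proportional to [partner][catalyst intermediate A]. So far as a fixed amount of partner has gone at the reading, one percent more charge becomes a larger percentage of what remains. The ratio of charge to remainder therefore multiplies the order in partner.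

That ratio can be reckoned in two ways for the spring run. Counting turnovers gives 1.96 per catalyst, each costing one partner, so 1.96 mM is gone and the ratio is 1.39. The fading rate gives another figure: the average rate up to the reading over the slope just after it comes to 2.92, if catalyst intermediate A holds steady.

The second figure is larger, and each way cheats. The count reads target alone, with second product and decomposed reagent unmeasured, so the partner taken by those two routes stands outside it. The slope rests on a rise comparable with the scatter of 1.5 percentage points.

The reckoning here takes their geometric mean, 2.01, as the gearing, partner charged over partner still free at the reading, and carries it to the flask as its order in partner. The change of catalyst charge is a guess.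

The forecast gives 2 and −0.8, holding that “extra charged partner adds fully to this small remainder”.

The simulation gives 1.8 and −0.31.

    starting material + free catalyst ⇌ catalyst intermediate A (K = 4500 /M, k = 10.0 /M/s)
    partner + catalyst intermediate A → free catalyst + target (k = 7.30 /M/s)
    second substrate + free catalyst ⇌ catalyst intermediate B (K = 61.0 /M, k = 6.70 /M/s)
    partner + catalyst intermediate B → free catalyst + second product (k = 4.50 /M/s)
    partner → decomposed reagent (k = 0.00270 /s)

At 2.00 min, with 83.3% of the starting material left and so still short of the reading, the flask has made 2.62 turnovers to target, costing 1.84 mM of partner, yet [partner] stands at 46.7% of its charge, a gearing of 2.14 at that moment beside the 2.01 carried for the reading, with 1.61 mM as decomposed reagent and 0.289 mM as second product. In the flask at 1.83 min the step to target uses partner 1.3 times as fast as the step to decomposed reagent, and by 20.0 min partner, the limiting reagent, is down to 0.0142% of its charge, with 2.85 mM as decomposed reagent.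

All runs were computed on assumed constants; scatter was added.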